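All runs come from a simulation for substances that don't exist; the scatter is artificial.

Single product here is what reagent makes of substrate, so I follow what is left of each, in equivalents of the substrate charged.

| setting | Thursday's | flask |
|---|---|---|
| substrate | 0.29 M | 0.29 M |
| reagent | 1.9 equiv | 0.950 equiv |
| remark | run made earlier |  |
| time |  | 8.0 d |

Thursday's run (percent of the substrate charged)

| time / h | substrate / % | single product / % | double product / % |
|---|---|---|---|
| 1.50 | 49.7 | 48.5 | 0 |
| 2.50 | 36.6 | 61.7 | 0 |
| 4.00 | 24.4 | 74.7 | 0.1 |
| 5.00 | 18.4 | 78.9 | 0 |
| 8.00 | 12.1 | 88.1 | 0.3 |
| 12.0 | 4.5 | 92.2 | 1.1 |
| 20.0 | 2.4 | 93.9 | 0.9 |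

(each reading ± 1 percentage point)

- a reading or a percentage of single product counts all its forms, free or not

- how much substrate there is at 8.0 d, in percent of the substrate charged
- how much single product there is at 8.0 d, in percent of the substrate charged
- how much double product there is at 8.0 d, in percent of the substrate charged

If substrate falls at K·c(substrate)·c(reagent), the slope of ln c(substrate) is K·c(reagent), so that slope, read from the substrate, gives the reagent left. Thursday's first reading, taken as plain second order, gives K = 0.290 /h per equivalent. Between 4.00 h and 20.0 h Thursday's slope reads 0.145 /h, so near 7.65% substrate I read about 0.500 equiv of reagent in that run, less than the 0.977 that one-to-one use leaves.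

I suppose this loss goes with the square of c(reagent). Dividing the two rates then removes time: dc(reagent)/dc(substrate) = 1 + w·c(reagent)/c(substrate). Taking the geometric mean of Thursday's reagent along ln c(substrate), I read w = 0.190, the reagent lost per reagent used on substrate when the two stand equal, a selectivity factor.

Integrating to c(reagent) = 0, with E the equivalents charged, leaves substrate (​1 − E(1 − w))^(1/(1 − w)). For my flask, where reagent is the limiting reagent, that is 16.4%. Subtraction would give the single product, but Thursday's last readings sum short by 2.8 percentage points. So I take that off too, along with Thursday's 0.9% double product as my estimate of what this flask loses that way, and I commit to about 79.9% single product.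

The forecast gives 7.5% substrate, 91.5% single product and 1% double product, holding that the slowing “suggests product inhibition”. The flask gives 14.8%, 81.9% and 0.519%.

    reagent + single product → double product (k = 0.00140 /M/min)
    crystals ⇌ single product, rate k2*(cs2 - [single product]) while solid is left; crystals form when [single product] > cs2 (solubility = 8.30 mM, k = 0.160 /min)
    substrate + single product → side product (k = 7.60 × 10⁻⁴ /M/min)
    2 reagent → homo dimer (k = 0.00150 /M/min)
    substrate + reagent → single product (k = 0.0170 /M/min)

In this flask reagent stands at 0% of its charge after 8.00 d, and my 16.4% substrate lies 1.6 points above what is found. With the same w, I reckon 63.5% substrate for the neighbour charged with 0.380 equiv of reagent and held for the same time. That neighbour holds 59.0% substrate and 31.8% single product, with side product, where one of it counts as two, at 9.06%.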